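## The problem

The target 9 is a 2,4-dibromo-3-methylphenol whose last ortho carbon is bonded to C1 of a 1,2-dimethylbicyclo[3.1.0]hexane. The locants used here are C1 (quaternary, aryl and methyl), C2 and C3 (CH2), C4 (ring-fusion CH), C5 (cyclopropane CH2) and C6 (ring-fusion C-methyl). There are three contiguous stereocentres, C1, C6 and C4; C1 and C6 are adjacent and fully substituted, and the C1–arene bond is crowded by the phenol oxygen. C4 and C6 are tied together by the cis-fused three-membered ring, so only two things must be decided: the absolute configuration at C1, and the face that carries C5, which in 9 is the face of the aryl group. C1 can settle the second point if the phenol on its own aryl group delivers the methylene, so the real task is C1 as a single enantiomer. Cationic arylation is no answer, because an allyl cation spanning C1–C6–C4 would be attacked at its secondary end. The aryl cyclopropane beside a free phenol opens under acid to a dihydrobenzofuran, so it should appear late and meet no protic or strong Lewis acid; the aryl bromides exclude late metalation. The enabling feature is seen once C5 is removed: a C4=C6 alkene appears, C1 becomes the far end of an allyl unit, and the arene carbon on C1 is ortho to oxygen. That array, O–C(aryl)=C(ortho)–C1–C6=C4, is the product pattern of an aryl allyl ether [3,3] shift in which C4 held the oxygen.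

## Retrosynthesis

**9 to 8.** The C–Br bond at the ortho carbon between hydroxyl and methyl is cut, leading to 4-bromo-2-[(1S,2R,5R)-1,2-dimethylbicyclo[3.1.0]hexan-2-yl]-5-methylphenol 8. In 8 this is the only activated open position; the other aromatic CH is meta to oxygen and wedged between the bicycle and bromine. Leaving this carbon unsubstituted until the end also keeps one ortho position free for the earlier C–C bond formation. The para bromine is kept because it comes with a cheap phenol and blocks the para position. The forward step must be an acid-free electrophilic bromination.

**8 to 6.** The two cyclopropane bonds C4–C5 and C6–C5 are cut, removing the methylene and giving 4-bromo-2-[(1R)-1,2-dimethylcyclopent-2-en-1-yl]-5-methylphenol 6. This removes two stereocentres at once and the cis fusion is automatic. The one open question, the face, is answered by the neighbouring phenol through a zinc-bound carbenoid 7. Cutting C1–C6 or closing the ring by alkylation would each need extra functional groups. The forward step must transfer methylene syn to the aryl group without strong acid.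

**6 to 4.** The arene–C1 bond is cut by a retro-Claisen shift through the ortho-dienone 5, giving the aryl ether 1-bromo-4-{[(1S)-2,3-dimethylcyclopent-2-en-1-yl]oxy}-2-methylbenzene 4. This is the one disconnection that forms the hindered bond intramolecularly, at the tertiary allyl terminus, and with the configuration of C1 copied from a secondary C–O stereocentre that is easy to make. The precursor has no quaternary carbon and no C–C bond between the two rings. The forward step needs a concerted, suprafacial shift that is faster than C–O heterolysis, and ortho regioselectivity.

**4 to 2 and 3.** The alkyl C4–O bond is cut to (R)-2,3-dimethylcyclopent-2-en-1-ol 2 and 4-bromo-3-methylphenol 3. Displacement at the carbinol carbon with inversion is preferred to forming the aryl–O bond because it runs cold and neutral; the alternative is kept in reserve. The forward step needs clean SN2 at an allylic carbon that ionises easily.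

**2 to 1.** The carbinol C–H bond is cut to 2,3-dimethylcyclopent-2-en-1-one 1. The α-methyl group makes the two flanks of the carbonyl very different, which is what a catalytic enantioselective reduction needs. Both 1 and 3 are commercial.

## Roads not taken

**Alternative 1:** The cut is at C6–CH3 and C4–C5. A methylcopper reagent would add to the β-carbon of (S)-3-(chloromethyl)-4-(2-methoxy-4-methylphenyl)-4-methylcyclopent-2-en-1-one A1, and the enolate would displace chloride to close the three-membered ring, giving bicyclic ketone A2.

- **Merits:** one operation makes two C–C bonds and both ring-fusion stereocentres, the cis fusion is automatic, and the cyclopropane forms under basic conditions with the phenol masked. In this it is better than the chosen plan, which depends on a directing effect and exposes a free phenol to zinc salts.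
- **Weak points:**
  - A1 already contains the C1 aryl quaternary stereocentre, so the hardest problem is only moved back.
  - The methyl group must add anti to the aryl group, a selectivity that rests on aryl against methyl at the neighbouring carbon.
  - The allylic chloride can be displaced directly by the cuprate.
  - The C3 carbonyl of A2 must be removed, and O-demethylation and two brominations follow.
- **Comparison:** the chosen plan makes C1 in three steps from commercial materials and is roughly half as long.

**Alternative 2:** The cut is at C1–C2. A chiral N-triflyl phosphoramide would protonate the alkene terminus of 1-[1-(2-methoxy-4-methylphenyl)ethenyl]cyclobutan-1-ol A3, and a cyclobutane carbon would migrate to the benzylic cation, giving (S)-2-(2-methoxy-4-methylphenyl)-2-methylcyclopentan-1-one A4.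

- **Merits:** the stereocentre is set catalytically in a configurationally robust ketone, with no labile allyl ether. In these respects it is better than the chosen plan, which relays stoichiometric chirality through two stereospecific steps that can each leak by ionisation.
- **Weak points:**
  - The ortho-methoxy group lengthens the life of the planar cation and crowds the ion pair on which the selectivity depends.
  - A3 needs its own preparation.
  - After A4, the C6 methyl and the alkene must be installed, the ether cleaved with the alkene present, and then cyclopropanation and both brominations carried out — about ten operations in all.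
- **Comparison:** the chosen plan has five steps and the free phenol is present exactly when it is needed as a directing group.

**Alternative 3:** The cut is at C1–C6. A Lewis acid such as BF3·OEt2 would open the epoxide of 3-(2-methoxy-4-methylphenyl)-1-methylbicyclo[4.1.0]hept-2-ene (oxirane anti to the cyclopropane) A5 at the benzylic carbon, and the cyclopropane carbon C6 would migrate, contracting the ring to aldehyde A6.

- **Merits:** this is the only road that forms the bond between the two quaternary carbons directly. The migration is stereospecific, which matches the chosen plan in fidelity at C1, and the cyclopropane is already in place.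
- **Weak points:**
  - The migrating carbon is part of a cyclopropane next to a developing cation, so cyclopropylcarbinyl opening and hydride shift compete.
  - The acid-labile aryl cyclopropane meets a Lewis acid.
  - A5 needs enantiocontrol plus a face-selective cyclopropanation and epoxidation.
  - The formyl group must be reduced to methyl before demethylation and bromination.
- **Comparison:** the chosen plan has simple precursors and introduces the sensitive ring only in the penultimate step.

Key step: step 3

Remark on the chemistry: the oxazaborolidine reduction of 1 is assumed to follow the usual model, with the methyl-bearing alkenyl flank as the large group, so the (S)-catalyst gives (R)-2; if the sense were opposite, the (R)-catalyst would be used and nothing else changes.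

## Route

Step 1
Reactants: 1 2,3-dimethylcyclopent-2-en-1-one
Product: 2 (R)-2,3-dimethylcyclopent-2-en-1-ol
Conditions: (S)-2-methyl-CBS-oxazaborolidine (10 mol %), BH3·SMe2, THF, 0 °C; MeOH, then aqueous work-up
Reagents that add atoms: none
Why: Corey–Bakshi–Shibata reduction; the ketone binds the catalyst–borane complex with the alkenyl flank as the large group, so hydride reaches one carbonyl face and sets the (R)-carbinol centre, and 1,2-reduction should outpace hydroboration of the tetrasubstituted alkene.

Step 2
Reactants: 2 (R)-2,3-dimethylcyclopent-2-en-1-ol; 3 4-bromo-3-methylphenol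
Product: 4 1-bromo-4-{[(1S)-2,3-dimethylcyclopent-2-en-1-yl]oxy}-2-methylbenzene
Conditions: PPh3, DIAD, toluene, 0 °C to rt
Reagents that add atoms: none
Why: Mitsunobu etherification; the acidic phenol displaces the activated hydroxyl by SN2 at the secondary allylic carbon with inversion, so the (R)-alcohol should give the (S)-ether, and the non-polar solvent and low temperature disfavour ionisation and attack at the tertiary allyl terminus.

Step 3
Reactants: 4 1-bromo-4-{[(1S)-2,3-dimethylcyclopent-2-en-1-yl]oxy}-2-methylbenzene
Product: 6 4-bromo-2-[(1R)-1,2-dimethylcyclopent-2-en-1-yl]-5-methylphenol, via ortho-dienone 5 (not isolated)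
Conditions: Eu(fod)3 (10 mol %), CHCl3 (ethanol-free), 50 °C
Reagents that add atoms: none
Why: Aromatic Claisen rearrangement: the europium complex binds the ether oxygen and polarises the C4–O bond, the ortho carbon bonds to C1 through a six-membered transition state in a concerted [3,3] shift while the alkene moves to C4=C6, and dienone 5 enolises to phenol 6. The closest known reaction type is the europium-catalysed rearrangement of enantioenriched aryl cycloalkenyl ethers with transfer of chirality. No ring is closed. The new quaternary stereocentre C1 is controlled by the ether stereocentre C4: the allyl unit is held in the five-membered ring, so the C–C bond must form on the face from which oxygen leaves, and the (S)-ether should give (R)-C1. The step needs ortho regioselectivity, which the substrate secures because the para carbon carries bromine and the second ortho carbon, squeezed between oxygen and methyl, cannot accept a fully substituted carbon. It also needs the concerted path to beat C–O heterolysis, which the low temperature and the absence of protic acid favour.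

Step 4
Reactants: 6 4-bromo-2-[(1R)-1,2-dimethylcyclopent-2-en-1-yl]-5-methylphenol
Product: 8 4-bromo-2-[(1S,2R,5R)-1,2-dimethylbicyclo[3.1.0]hexan-2-yl]-5-methylphenol, via iodomethylzinc phenoxide 7 (not isolated)
Conditions: Et2Zn (1.2 equiv), CH2Cl2, −15 °C; then CH2I2 (1.5 equiv), −15 °C to rt; aqueous NH4Cl/NH3 quench
Reagents that add atoms: diiodomethane, ICI
Why: Phenol-directed Simmons–Smith cyclopropanation (Furukawa conditions); Et2Zn deprotonates the hydroxyl and exchange with CH2I2 gives the aryloxy(iodomethyl)zinc 7, a reactive carbenoid tethered to C1 through the arene, so methylene should be delivered to the alkene face on the side of the aryl group. C4 and C6 are set together, cis-fused and syn to the arene.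

Step 5
Reactants: 8 4-bromo-2-[(1S,2R,5R)-1,2-dimethylbicyclo[3.1.0]hexan-2-yl]-5-methylphenol
Product: 9 2,4-dibromo-6-[(1S,2R,5R)-1,2-dimethylbicyclo[3.1.0]hexan-2-yl]-3-methylphenol
Conditions: NBS (1.05 equiv), i-Pr2NH (10 mol %), CH2Cl2, 0 °C, dark
Reagents that add atoms: N-bromosuccinimide, O=C1CCC(=O)N1Br
Why: Amine-promoted ortho-bromination of a phenol with NBS (electrophilic aromatic substitution); the only open activated position is the ortho carbon between hydroxyl and methyl, the medium stays free of acid so the aryl cyclopropane should survive, and no stereocentre is touched.

## Compound list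

1 | 2,3-dimethylcyclopent-2-en-1-one | CC1=C(C)C(=O)CC1 | starting material
2 | (R)-2,3-dimethylcyclopent-2-en-1-ol | O[C@@H]1CCC(C)=C1C | intermediate
3 | 4-bromo-3-methylphenol | Cc1cc(O)ccc1Br | starting material
4 | 1-bromo-4-{[(1S)-2,3-dimethylcyclopent-2-en-1-yl]oxy}-2-methylbenzene | Cc1cc(O[C@H]2CCC(C)=C2C)ccc1Br | intermediate
5 | 4-bromo-6-[(1S)-1,2-dimethylcyclopent-2-en-1-yl]-3-methylcyclohexa-2,4-dien-1-one (ortho-dienone; quaternary carbon arranged in space as in 6, the descriptor changes only with the priorities; the ring CH is transient and its configuration is not assigned) | O=C1C=C(C)C(Br)=CC1[C@]2(C)CCC=C2C | intermediate (not isolated)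
6 | 4-bromo-2-[(1R)-1,2-dimethylcyclopent-2-en-1-yl]-5-methylphenol | Cc1cc(O)c([C@]2(C)CCC=C2C)cc1Br | intermediate
7 | {4-bromo-2-[(1R)-1,2-dimethylcyclopent-2-en-1-yl]-5-methylphenoxy}(iodomethyl)zinc | Cc1cc(O[Zn]CI)c([C@]2(C)CCC=C2C)cc1Br | intermediate (not isolated)
8 | 4-bromo-2-[(1S,2R,5R)-1,2-dimethylbicyclo[3.1.0]hexan-2-yl]-5-methylphenol | Cc1cc(O)c([C@]2(C)CC[C@@H]3C[C@@]32C)cc1Br | intermediate
9 | 2,4-dibromo-6-[(1S,2R,5R)-1,2-dimethylbicyclo[3.1.0]hexan-2-yl]-3-methylphenol | Cc1c(Br)cc([C@]2(C)CC[C@@H]3C[C@@]32C)c(O)c1Br | target

## Step count and risks

Total: 5 steps. Longest linear sequence: 5 steps (1 to 2 to 4 to 6 to 8 to 9); phenol 3 enters at step 2.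

**Step 3 (key step).**
- **Risk:** heterolysis of the C4–O bond. The 2,3-dimethylcyclopentenyl unit gives a tertiary-allylic cation, and a contact ion pair with the aryloxide can lose a proton (fragmentation to phenol and diene) or recombine without memory of the face. The result would be material loss and leaking chirality transfer. A thermal run in N,N-diethylaniline is the first change of conditions.
- **Fallback:** the absolute configuration is taken from a resolution instead; it sets out from 6 of insufficient enantiopurity and comes back at 6. The phenol is acylated with (1S)-camphanic chloride (Et3N, DMAP, CH2Cl2) to give 4-bromo-2-[(1R)-1,2-dimethylcyclopent-2-en-1-yl]-5-methylphenyl (1S,4R)-camphanate F1, together with the ester of the enantiomeric phenol, 4-bromo-2-[(1S)-1,2-dimethylcyclopent-2-en-1-yl]-5-methylphenyl (1S,4R)-camphanate F2. The diastereomers are separated by crystallisation or chromatography, and F1 is saponified (LiOH, THF/H2O, extraction at pH 8) to return 6. The rearrangement is then only asked to make the bond and can be run on 4 of any enantiopurity under whichever regime gives most material.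

**Step 2.**
- **Risk:** ionisation of the activated alcohol to the same stabilised cation before the phenoxide attacks, seen as incomplete inversion, attack at the tertiary terminus or elimination.
- **Fallback:** the other C–O bond is formed, so the carbinol carbon is never activated; it sets out from 1 and comes back at 4. Reduction of 1 as in step 1, but with the (R)-oxazaborolidine, gives (S)-2,3-dimethylcyclopent-2-en-1-ol F3. Ullmann-type O-arylation of F3 with commercial 1-bromo-4-iodo-2-methylbenzene (Cc1cc(I)ccc1Br; CuI, 3,4,7,8-tetramethyl-1,10-phenanthroline, Cs2CO3, toluene, 80 °C) should engage the iodide selectively and give 4 with retention, since the stereocentre is a spectator.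

**Step 4.**
- **Risk:** ring closure of the free phenol onto the alkene of 6 or onto the new cyclopropane of 8, promoted by the zinc iodide that builds up; or methylene transfer by untethered carbenoid to the methyl face.
- **Fallback:** the hydroxyl is capped with a group that still binds zinc and comes off without acid; it sets out from 6 and comes back at 8. SEMCl and i-Pr2NEt in CH2Cl2 give {2-[(4-bromo-2-[(1R)-1,2-dimethylcyclopent-2-en-1-yl]-5-methylphenoxy)methoxy]ethyl}trimethylsilane F4, whose acetal oxygens can hold the carbenoid on the aryl face. Cyclopropanation (Et2Zn, CH2I2, CH2Cl2, 0 °C) gives {2-[(4-bromo-2-[(1S,2R,5R)-1,2-dimethylbicyclo[3.1.0]hexan-2-yl]-5-methylphenoxy)methoxy]ethyl}trimethylsilane F5, and TBAF in THF at 60 °C releases 8.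

**Step 5.**
- **Risk:** attack of the electrophile on the electron-rich aryl cyclopropane with participation of the phenol oxygen (ring opening), competing with substitution at a carbon crowded by hydroxyl and methyl.
- **Fallback:** both bromines are carried from the start, so the cyclopropane never meets a brominating agent; it sets out from 2 and comes back at 9.
  - Commercial 2-bromo-3-methylphenol (Cc1cccc(O)c1Br) is brominated para to the hydroxyl with Bu4NBr3 to give 2,4-dibromo-3-methylphenol F6.
  - Mitsunobu coupling with 2 as in step 2 gives 1,3-dibromo-4-{[(1S)-2,3-dimethylcyclopent-2-en-1-yl]oxy}-2-methylbenzene F7.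
  - The Claisen shift of step 3 can then reach only the single free ortho carbon and gives 2,4-dibromo-6-[(1R)-1,2-dimethylcyclopent-2-en-1-yl]-3-methylphenol F8.
  - The directed cyclopropanation of step 4 converts F8 into 9.

## Further compounds

F1 | step 3 | 4-bromo-2-[(1R)-1,2-dimethylcyclopent-2-en-1-yl]-5-methylphenyl (1S,4R)-4,7,7-trimethyl-3-oxo-2-oxabicyclo[2.2.1]heptane-1-carboxylate | Cc1cc(OC(=O)[C@@]23CC[C@@](C)(C(=O)O2)C3(C)C)c([C@]2(C)CCC=C2C)cc1Br
F2 | step 3 | 4-bromo-2-[(1S)-1,2-dimethylcyclopent-2-en-1-yl]-5-methylphenyl (1S,4R)-4,7,7-trimethyl-3-oxo-2-oxabicyclo[2.2.1]heptane-1-carboxylate | Cc1cc(OC(=O)[C@@]23CC[C@@](C)(C(=O)O2)C3(C)C)c([C@@]2(C)CCC=C2C)cc1Br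
F3 | step 2 | (S)-2,3-dimethylcyclopent-2-en-1-ol | O[C@H]1CCC(C)=C1C
F4 | step 4 | {2-[(4-bromo-2-[(1R)-1,2-dimethylcyclopent-2-en-1-yl]-5-methylphenoxy)methoxy]ethyl}trimethylsilane | Cc1cc(OCOCC[Si](C)(C)C)c([C@]2(C)CCC=C2C)cc1Br
F5 | step 4 | {2-[(4-bromo-2-[(1S,2R,5R)-1,2-dimethylbicyclo[3.1.0]hexan-2-yl]-5-methylphenoxy)methoxy]ethyl}trimethylsilane | Cc1cc(OCOCC[Si](C)(C)C)c([C@]2(C)CC[C@@H]3C[C@@]32C)cc1Br
F6 | step 5 | 2,4-dibromo-3-methylphenol | Cc1c(Br)ccc(O)c1Br
F7 | step 5 | 1,3-dibromo-4-{[(1S)-2,3-dimethylcyclopent-2-en-1-yl]oxy}-2-methylbenzene | Cc1c(Br)ccc(O[C@H]2CCC(C)=C2C)c1Br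
F8 | step 5 | 2,4-dibromo-6-[(1R)-1,2-dimethylcyclopent-2-en-1-yl]-3-methylphenol | Cc1c(Br)cc([C@]2(C)CCC=C2C)c(O)c1Br
A1 | alternative 1 | (S)-3-(chloromethyl)-4-(2-methoxy-4-methylphenyl)-4-methylcyclopent-2-en-1-one | COc1cc(C)ccc1[C@]2(C)CC(=O)C=C2CCl
A2 | alternative 1 | (1R,4R,5S)-4-(2-methoxy-4-methylphenyl)-4,5-dimethylbicyclo[3.1.0]hexan-2-one | COc1cc(C)ccc1[C@]2(C)CC(=O)[C@@H]3C[C@@]32C
A3 | alternative 2 | 1-[1-(2-methoxy-4-methylphenyl)ethenyl]cyclobutan-1-ol | COc1cc(C)ccc1C(=C)C1(O)CCC1
A4 | alternative 2 | (S)-2-(2-methoxy-4-methylphenyl)-2-methylcyclopentan-1-one | COc1cc(C)ccc1[C@]2(C)CCCC2=O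
A5 | alternative 3 | 4-(2-methoxy-4-methylphenyl)-1-methyl-3-oxatricyclo[5.1.0.0(2,4)]octane, the 2,3-epoxide of 3-(2-methoxy-4-methylphenyl)-1-methylbicyclo[4.1.0]hept-2-ene with the oxirane anti to the cyclopropane CH2 | COc1cc(C)ccc1[C@]12CC[C@@H]3C[C@]3(C)[C@H]1O2
A6 | alternative 3 | (1S,2S,5R)-2-(2-methoxy-4-methylphenyl)-1-methylbicyclo[3.1.0]hexane-2-carbaldehyde | COc1cc(C)ccc1[C@]2(C=O)CC[C@@H]3C[C@@]32C
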